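The meeting on the flask began with an easy step: each L takes one E and one Q, so [E] and [Q] fall by equal amounts, and I, taking the minutes, proposed to follow their mean [m], which starts at 1.98 M.

| flask | E | Q | temperature | remark | time |
|---|---|---|---|---|---|
| red | 2 M | 1.96 M | 25 °C | the very flask that is asked about, followed so far |  |
| ochre | 2 M | 2.9 M | 20 °C | run made earlier |  |
| flask | 2.0 M | 1.96 M | 25 °C |  | 1.0 h |

| run | time / min | L / % |
|---|---|---|
| red | 6.00 | 37.3 |
| red | 15.0 | 59.3 |
| red | 30.0 | 74.0 |
| red | 50.0 | 82.6 |
| ochre | 15.0 | 62.5 |
| ochre | 30.0 | 80.6 |
| ochre | 50.0 | 89.5 |
| ochre | 60.0 | 93.3 |

(standard deviation of a reading: 0.3 percentage points)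

- Monday's: at 1.0 h raise the temperature by 25 K, then wait 30 min
- Sunday's: at 1.0 h take out 90% of the L then present, then wait 30 min
- Wednesday's: change nothing and wait 30 min more

- L, in percent of the E first charged, at 1.0 h
- the option that brings most further L ("none" if no option brings more than 2 percentage points) (Monday's / Sunday's / Wednesday's / none)
- L present, with what was taken out counted in, in percent of the E first charged, after Monday's
- L present, with what was taken out counted in, in percent of the E first charged, after Wednesday's

- removed L is counted in
- what was read earlier has a scatter of 0.3 percentage points, one standard deviation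
- what may be going on: E + Q -> L

I argued that for E + Q -> L with rate k[E][Q], and so long as [E] and [Q] differ by little compared with [m], a turnover count, the starting [m] divided by the present [m] less one, grows in step with time. The last red reading, 82.6% at 50.0 min, gives a count of 5.04, so I took 9.93 min as the turnover time, the time in which the count grows by one, a reading that carries the scatter; the reading at 30.0 min gives 10.1 min.

Counting forward, I put the flask at 6.04 turnovers at 1.0 h, hence L at 84.9%, and at 9.07 turnovers after Wednesday's, hence L at 89.2%. Q, charged below E, is the limiting reagent, which puts the ceiling for L at 98.0% of the E charged.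

The forecaster then gave 84.8% and 89.1%, each a little under my figures, and held that Sunday's equals Wednesday's, saying “Removing L does nothing if the reaction is irreversible”. For Monday's the forecaster gave 96%, which stays below the ceiling, and named Monday's as the best option.

The flask gave 84.9% at 1.0 h, 89.1% after Wednesday's and 96.4% after Monday's, and the best option was Monday's, with a gain of 11 percentage points against 4.2 points for Wednesday's.

    E + Q → L (k = 8.48 × 10⁻⁴ M⁻¹ s⁻¹, Ea = 77.0 kJ mol⁻¹)
    (constants at 25 °C)

In this flask 1.0 h is 6.04 turnovers of 9.93 min, with L at 84.9%, while the half-life of E by the step from E + Q to L has lengthened from 0.20 h at 0.124 h to 0.87 h at 1.00 h, which is longer than the 30 min of further time. A repeat of this flask at 0 °C, with the same charges and time, holds 25.8% L at 1.00 h, which the same count reads as 0.352 turnovers and so a turnover time of 170 min, far longer than the 9.93 min of the flask.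

(The data come from a simulation from invented constants; noise was put on by code.)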